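The earlier runs and the new flask were computed with constants of no real substance; the scatter is artificial.

**The ceiling.** I started from a one-step world in which one reagent makes one product. There the reagent, charged in the smaller amount, is the limiting reagent. Product, as a fraction of the starting material charged, cannot pass the ratio of the two charges, 94.7%, which I called the ceiling. Starting material left cannot fall below 5.33%.

- west: starting material 1.5 M; reagent 1.42 M; free catalyst 76 mM; run made earlier
- flask: starting material 1.5 M; reagent 1.42 M; free catalyst 38 mM; time 12 h

west run (percent of the starting material charged)

| time / h | product / % | starting material / % |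
|---|---|---|
| 0.250 | 6.9 | 92.0 |
| 0.667 | 20.2 | 79.1 |
| 1.50 | 41.7 | 58.0 |
| 4.00 | 78.0 | 21.9 |

(standard deviation of a reading: 0.3 percentage points)

- no earlier run changes the charge of free catalyst; that part of a forecast is a guess

- concentration of product at 12 h, in M
- concentration of starting material at 12 h, in M

**Two reckonings.** No earlier run varied the catalyst, so I guessed first order in it, and the flask's 12 h counted as 6.00 h of the west run. First, I let starting material decay exponentially with the constant from the last west reading, 0.380 h⁻¹, which left 10.2%. Second, I let the gap between product and the ceiling close exponentially, with 0.434 h⁻¹, which left 12.3%.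

**Which cheats.** From the first west reading to the last, the first constant rose from 0.334 h⁻¹ to 0.380 h⁻¹, and the second from 0.303 h⁻¹ to 0.434 h⁻¹, a larger drift. So the second form, which slows as reagent goes, was the one that cheated. I committed to 10.2% left, which stands above the floor.

**The forecast.** It gave 0.15 M of starting material and 1.35 M of product, on the same guess: “first order in catalyst, so 12 h at half catalyst equals 6 h of the west run”.

**The flask.** It gave 0.154 M of starting material, 10.3% of the charge, and 1.35 M of product, 89.7%, under the ceiling. The steps were these.

    starting material + catalyst intermediate B → catalyst intermediate C (k = 0.240 L mol⁻¹ min⁻¹)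
    catalyst intermediate C → free catalyst + product (k = 0.530 min⁻¹)
    catalyst intermediate A ⇌ catalyst intermediate B (K = 1.30, k = 18.0 min⁻¹)
    reagent + free catalyst → catalyst intermediate A (k = 0.410 L mol⁻¹ min⁻¹)

**The neighbour.** A neighbouring flask, otherwise the same, was charged with 0.57 M of reagent, so its ceiling was 38.0% and its floor 62.0%. That floor stands above the 10.2% of my decay, so I read the ceiling as its answer. At 12.0 h that neighbouring flask held product at 38.0%, starting material at 62.0%, and reagent at 0.00897% of its own charge.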